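- noon: starting material 0.40 M; reagent 2.4 M; capture agent 0.24 M; run made earlier
- flask: starting material 0.80 M; reagent 2.40 M; capture agent 0.240 M; time 30 h

noon run (percent of the starting material charged)

| time / h | single product / % | double product / % |
|---|---|---|
| 0.833 | 19.3 | 0.2 |
| 1.50 | 28.8 | 0.9 |
| 2.50 | 38.0 | 2.9 |
| 3.00 | 40.0 | 4.6 |

(each reading ± 0.3 percentage points)

- steps under discussion: starting material + reagent -> single product; reagent + single product <-> double product; single product + capture agent -> trapped intermediate

- time, not beyond 30 h, at which the flask holds most single product
- the amount of single product, in percent of the starting material charged, at that time

The ratio of capture agent to starting material charged, 30.0% in the flask, is the capture ceiling C, the largest share of the charge that can end as trapped intermediate, since each capture agent takes one single product. With C below one, the capture agent is the limiting reagent of that step. If C is reached and the starting material is used up, single and double product together level off at 70.0%.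

My own reckoning replaces the rising trapped curve by its mean line. In the noon run, the first reading of single and double product gives a first-order loss of starting material of about 0.260 h⁻¹. By 3.00 h the readings therefore fall short by 9.61% of the charge, which is read as trapped intermediate. The flask holds the same molar reagent and capture agent, so in percent of its charge it starts on the same curve, with a slope of 0.0320 h⁻¹. That line meets C at a knee near 9.36 h. The line should err early: as the capture agent thins, the true curve should bend below it, so the knee is rounded. Near it, 8.77% of the starting material remains, and single product should peak there, below 61.2% by whatever double product holds.

The forecast gives 46% at 8.5 h, earlier than this knee, and adds: “The peak is broad”.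

    starting material + reagent → single product (k = 0.121 M⁻¹ h⁻¹)
    reagent + single product ⇌ double product (K = 1.14 M⁻¹, k = 0.0270 M⁻¹ h⁻¹)
    single product + capture agent → trapped intermediate (k = 0.683 M⁻¹ h⁻¹)

The flask peaks at 46.3% at 7.79 h. While capture agent was there, trapped intermediate rose to 10.3% at 3.00 h, and by 30.0 h, with 0.144% of the capture agent left, it stood at 30.0%, at C, while single product and double product held 35.2% and 34.5%. In the neighbour flask with 1.4 M of starting material, C is 17.1%, and trapped intermediate ends at 17.1%.

The numbers in the tables stem from a simulated flask for substances that don't exist; scatter was added.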